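The retrosynthesis removes thirteen benzyl groups and a blocking bromine, cuts the lower C3–O gallate ester, then cuts O1–C2 and C3–C4 of upper ring C together, then C4–C4a (aryllithium plus aldehyde) and the lower C6–CHO bond.
The feature used is upper ring C (O1, C2, C3, C4, C4a, C8a): aryl at C2, gallate at C3 and the lower flavan at C4 sit beside the ring-A oxygen O1, the retron of an ortho-quinone methide (O1=C8a–C4a=C4) and a Z-enol gallate (C2=C3).
Forward, the lower chroman comes intact from (−)-epicatechin (benzylation, C8 bromination, silylation, C6 formylation) and ring A is added as a lithiated bromophenol to give a diaryl carbinol.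
Upper ring C closes last in a hetero-[4+2] step that also delivers ring B and the upper gallate; desilylation, the second gallate and hydrogenolysis finish the synthesis.
Lower C2/C3 come from epicatechin; upper C2/C3 cis from the Z-alkene, C3/C4 trans from endo addition to the Z-methide, and the absolute sense from a chiral phosphoric acid.

Key step: step 8

Locants: "upper" is the epiafzelechin unit and "lower" the epicatechin unit; primed locants are ring-B positions of the unit named; TBS is tert-butyldimethylsilyl.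
The phosphoric acid meant in step 8 is the antipode that opens the face leading to the (2R,3R) upper unit. A wrong-face adduct would be a diastereomer, because the lower unit is enantiopure, and could be separated.

Step 1
Reactants: 1 (−)-epicatechin
Product: 2 5,7,3',4'-tetra-O-benzyl-(−)-epicatechin (2R,3R; C3 hydroxyl free)
Conditions: BnBr (4.4 equiv), K2CO3, DMF, 0 °C → rt
Reagents that add atoms: benzyl bromide, BrCc1ccccc1
Why: Williamson etherification in which K2CO3 deprotonates only the four phenols, so the secondary C3 alcohol stays free, and the low temperature limits C-benzylation and base-induced C2 epimerisation.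

Step 2
Reactants: 2 5,7,3',4'-tetra-O-benzyl-(−)-epicatechin
Product: 3 8-bromo-5,7,3',4'-tetra-O-benzyl-(−)-epicatechin
Conditions: NBS (1.0 equiv), CH2Cl2, −78 °C → rt
Reagents that add atoms: N-bromosuccinimide, O=C1CCC(=O)N1Br
Why: Electrophilic aromatic bromination goes to ring A, which is far more electron-rich than the catechol ring, and within ring A to C8, the position that reacts first in 5,7-di-O-benzylflavans; this leaves C6 as the only free ring-A position.

Step 3
Reactants: 3 8-bromo-5,7,3',4'-tetra-O-benzyl-(−)-epicatechin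
Product: 4 8-bromo-5,7,3',4'-tetra-O-benzyl-3-O-TBS-(−)-epicatechin
Conditions: TBSOTf, 2,6-lutidine, CH2Cl2, 0 °C
Reagents that add atoms: tert-butyldimethylsilyl triflate, CC(C)(C)[Si](C)(C)OS(=O)(=O)C(F)(F)F
Why: Silylation of the hindered axial secondary alcohol with a silyl triflate and a non-nucleophilic base; the silyl ether should survive the organolithium and acid steps and can later be removed with fluoride beside esters and benzyl ethers.

Step 4
Reactants: 4 8-bromo-5,7,3',4'-tetra-O-benzyl-3-O-TBS-(−)-epicatechin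
Product: 5 8-bromo-6-formyl-5,7,3',4'-tetra-O-benzyl-3-O-TBS-(−)-epicatechin
Conditions: POCl3, DMF, 0 → 50 °C; then aq. NaOAc
Reagents that add atoms: N,N-dimethylformamide, CN(C)C=O (formyl carbon); water, O (formyl oxygen on hydrolysis of the iminium salt)
Why: Vilsmeier–Haack formylation, in which the weakly electrophilic chloroiminium ion attacks only the phloroglucinol-type ring at its one free position C6 (between two benzyloxy groups, para to O1) and should leave ring B, the benzyl ethers and the secondary silyl ether alone.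

Step 5
Reactants: 6 3,5-bis(benzyloxy)phenol
Product: 7 2-bromo-3,5-bis(benzyloxy)phenol
Conditions: NBS (1.0 equiv), i-Pr2NH (10 mol%), CH2Cl2, −78 → 0 °C
Reagents that add atoms: N-bromosuccinimide, O=C1CCC(=O)N1Br
Why: Amine-mediated ortho-bromination of a phenol, in which the N-bromoamine is delivered through a hydrogen bond to the phenol OH, so the two equivalent ortho positions should react in preference to C4 between the benzyloxy groups.

Step 6
Reactants: 7 2-bromo-3,5-bis(benzyloxy)phenol; 5 8-bromo-6-formyl-5,7,3',4'-tetra-O-benzyl-3-O-TBS-(−)-epicatechin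
Product: 9 [4,6-bis(benzyloxy)-2-hydroxyphenyl][8-bromo-5,7,3',4'-tetra-O-benzyl-3-O-TBS-epicatechin-6-yl]methanol (both carbinol epimers), via lithium 3,5-bis(benzyloxy)-2-lithiophenoxide 8 (not isolated)
Conditions: 7 (1.5 equiv), n-BuLi (just under 2 equiv per 7), THF, −78 °C; then 5, −78 → −30 °C; aq. NH4Cl
Reagents that add atoms: none
Why: Deprotonation followed by bromine–lithium exchange gives the ortho-lithiophenoxide, whose 1,2-addition to the aldehyde should be much faster at −78 °C than exchange with the C8 bromide of 5; the carbinol centre forms as both epimers, which is immaterial because step 8 planarises it.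

Step 7
Reactants: 10 3,4,5-tris(benzyloxy)benzoic acid; 11 1-(benzyloxy)-4-ethynylbenzene
Product: 12 (Z)-2-[4-(benzyloxy)phenyl]ethenyl 3,4,5-tris(benzyloxy)benzoate
Conditions: [RuCl2(p-cymene)]2 (1 mol%), P(4-ClC6H4)3 (3 mol%), DMAP (4 mol%), toluene, 60 °C
Reagents that add atoms: none
Why: Ruthenium-catalysed anti-Markovnikov hydro-oxycarbonylation of a terminal alkyne, in which the carboxylate adds to the α-carbon of a ruthenium vinylidene and protodemetalation gives the Z-enol ester, the geometry that becomes the upper 2,3-cis relationship.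

Step 8
Reactants: 9 [4,6-bis(benzyloxy)-2-hydroxyphenyl][8-bromo-5,7,3',4'-tetra-O-benzyl-3-O-TBS-epicatechin-6-yl]methanol; 12 (Z)-2-[4-(benzyloxy)phenyl]ethenyl 3,4,5-tris(benzyloxy)benzoate
Product: 14 5,7,4'-tri-O-benzyl-3-O-[3,4,5-tris(benzyloxy)benzoyl]epiafzelechin-(4β→6)-8-bromo-5,7,3',4'-tetra-O-benzyl-3-O-TBS-epicatechin (upper unit 2,3-cis-3,4-trans), via Z-ortho-quinone methide 13 (not isolated)
Conditions: the appropriate enantiomer of 3,3'-bis(2,4,6-triisopropylphenyl)-1,1'-binaphthalene-2,2'-diyl hydrogen phosphate (10 mol%), 12 (1.5 equiv), 4 Å MS, toluene, −20 °C → rt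
Reagents that add atoms: none
Why: Proposed new method: the phosphoric acid dehydrates 9 to the doubly aryl-stabilised ortho-quinone methide 13 and, hydrogen-bonded to its carbonyl oxygen, activates it for an asynchronous inverse-demand hetero-[4+2] addition of 12, in which the acyloxy-bearing carbon (future C3) bonds to the methide carbon C4 because the complementary charge then rests at C2 as a 4-benzyloxybenzyl cation (the styrene-type polarisation outweighs the weak donor effect of the acyloxy oxygen), and the ring-A oxygen closes O1–C2. The closest known reaction type is the chiral-phosphoric-acid-catalysed [4+2] cycloaddition of ortho-quinone methides generated from ortho-hydroxybenzyl alcohols with styrenes and enamides, which has not been shown for β-acyloxystyrenes. Ring C (O1, C2, C3, C4, C4a, C8a) closes in the cycloaddition itself, which in the stepwise limit is a 6-exo-trig capture of the C2 benzylic cation by the phenolic oxygen. C2 and C3 become cis because both new bonds form on one face of the Z-alkene; C4 becomes trans to C3 because allylic strain with the C5 benzyloxy group turns the bulky flavanyl substituent of 13 toward the carbonyl oxygen (Z-methide) and the aryl and gallate groups of 12 approach endo; the absolute configuration follows from the face left open by the chiral phosphate, the remote lower unit having little say. The step needs regioselectivity (C3 to C4), transfer of the Z-geometry and face selectivity: the 4-alkoxyaryl group should secure the first, a non-polar solvent and low temperature should keep the C2 cation too short-lived to rotate or be trapped by the gallate carbonyl, and the catalyst antipode is matched to the required face.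

Step 9
Reactants: 14 the protected dimer with lower 3-O-TBS
Product: 15 5,7,4'-tri-O-benzyl-3-O-[3,4,5-tris(benzyloxy)benzoyl]epiafzelechin-(4β→6)-8-bromo-5,7,3',4'-tetra-O-benzylepicatechin (lower C3 hydroxyl free)
Conditions: TBAF, AcOH, THF, 0 °C → rt
Reagents that add atoms: none
Why: Fluoride-induced silyl ether cleavage driven by the Si–F bond; buffering with acetic acid keeps the medium non-basic so the upper gallate ester should neither migrate nor cleave, and no stereocentre is touched.

Step 10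
Reactants: 15 the dimer with free lower C3 hydroxyl; 10 3,4,5-tris(benzyloxy)benzoic acid
Product: 16 5,7,4'-tri-O-benzyl-3-O-[3,4,5-tris(benzyloxy)benzoyl]epiafzelechin-(4β→6)-8-bromo-5,7,3',4'-tetra-O-benzyl-3-O-[3,4,5-tris(benzyloxy)benzoyl]epicatechin
Conditions: 10 (3 equiv), DCC, DMAP, CH2Cl2, rt
Reagents that add atoms: none
Why: Steglich esterification, in which DCC activates the acid as its O-acylisourea and DMAP transfers the acyl group to the hindered axial hydroxyl; the alcohol C–O bond is not broken, so lower C3 keeps its configuration.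

Step 11
Reactants: 16 the perbenzylated bromo bis-gallate
Product: 17 epiafzelechin 3-O-gallate-(4β→6)-epicatechin 3-O-gallate (CNP0169607.1; upper unit 2R,3R,4S; lower unit 2R,3R)
Conditions: H2 (1 atm), Pd(OH)2/C, Et3N (1.5 equiv), THF/MeOH, rt
Reagents that add atoms: none
Why: Heterogeneous hydrogenolysis over Pd(OH)2 on carbon should cleave all thirteen benzyl ethers and reduce the aryl C–Br bond, with Et3N capturing the HBr that would threaten the acid-labile interflavan bond; the benzoate esters and the chroman C2–O bonds are expected to survive.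

Compound list
1 | (−)-epicatechin (2R,3R) | O[C@@H]1Cc2c(O)cc(O)cc2O[C@@H]1c1ccc(O)c(O)c1 | starting material
2 | 5,7,3',4'-tetra-O-benzyl-(−)-epicatechin | O[C@@H]1Cc2c(OCc3ccccc3)cc(OCc3ccccc3)cc2O[C@@H]1c1ccc(OCc2ccccc2)c(OCc2ccccc2)c1 | intermediate
3 | 8-bromo-5,7,3',4'-tetra-O-benzyl-(−)-epicatechin | O[C@@H]1Cc2c(OCc3ccccc3)cc(OCc3ccccc3)c(Br)c2O[C@@H]1c1ccc(OCc2ccccc2)c(OCc2ccccc2)c1 | intermediate
4 | 8-bromo-5,7,3',4'-tetra-O-benzyl-3-O-TBS-(−)-epicatechin | CC(C)(C)[Si](C)(C)O[C@@H]1Cc2c(OCc3ccccc3)cc(OCc3ccccc3)c(Br)c2O[C@@H]1c1ccc(OCc2ccccc2)c(OCc2ccccc2)c1 | intermediate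
5 | 8-bromo-6-formyl-5,7,3',4'-tetra-O-benzyl-3-O-TBS-(−)-epicatechin | CC(C)(C)[Si](C)(C)O[C@@H]1Cc2c(OCc3ccccc3)c(C=O)c(OCc3ccccc3)c(Br)c2O[C@@H]1c1ccc(OCc2ccccc2)c(OCc2ccccc2)c1 | intermediate
6 | 3,5-bis(benzyloxy)phenol | Oc1cc(OCc2ccccc2)cc(OCc2ccccc2)c1 | starting material
7 | 2-bromo-3,5-bis(benzyloxy)phenol | Oc1cc(OCc2ccccc2)cc(OCc2ccccc2)c1Br | intermediate
8 | lithium 3,5-bis(benzyloxy)-2-lithiophenoxide (not isolated) | [Li]Oc1cc(OCc2ccccc2)cc(OCc2ccccc2)c1[Li] | intermediate
9 | [4,6-bis(benzyloxy)-2-hydroxyphenyl][8-bromo-5,7,3',4'-tetra-O-benzyl-3-O-TBS-epicatechin-6-yl]methanol (both carbinol epimers) | OC(c2c(OCc4ccccc4)c(Br)c3c(c2OCc4ccccc4)C[C@@H](O[Si](C)(C)C(C)(C)C)[C@@H](c5ccc(OCc4ccccc4)c(OCc4ccccc4)c5)O3)c1c(O)cc(OCc4ccccc4)cc1OCc4ccccc4 | intermediate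
10 | 3,4,5-tris(benzyloxy)benzoic acid | OC(=O)c1cc(OCc2ccccc2)c(OCc2ccccc2)c(OCc2ccccc2)c1 | starting material
11 | 1-(benzyloxy)-4-ethynylbenzene | C#Cc1ccc(OCc2ccccc2)cc1 | starting material
12 | (Z)-2-[4-(benzyloxy)phenyl]ethenyl 3,4,5-tris(benzyloxy)benzoate | O=C(O/C=C\c1ccc(OCc2ccccc2)cc1)c1cc(OCc2ccccc2)c(OCc2ccccc2)c(OCc2ccccc2)c1 | intermediate
13 | (Z)-3,5-bis(benzyloxy)-6-[(8-bromo-5,7,3',4'-tetra-O-benzyl-3-O-TBS-epicatechin-6-yl)methylidene]cyclohexa-2,4-dien-1-one (ortho-quinone methide, not isolated) | O=C1/C(=C\c2c(OCc4ccccc4)c(Br)c3c(c2OCc4ccccc4)C[C@@H](O[Si](C)(C)C(C)(C)C)[C@@H](c5ccc(OCc4ccccc4)c(OCc4ccccc4)c5)O3)C(OCc4ccccc4)=CC(OCc4ccccc4)=C1 | intermediate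
14 | 5,7,4'-tri-O-benzyl-3-O-[3,4,5-tris(benzyloxy)benzoyl]epiafzelechin-(4β→6)-8-bromo-5,7,3',4'-tetra-O-benzyl-3-O-TBS-epicatechin | O=C(O[C@@H]1[C@@H](c2c(OCc4ccccc4)c(Br)c3c(c2OCc4ccccc4)C[C@@H](O[Si](C)(C)C(C)(C)C)[C@@H](c5ccc(OCc4ccccc4)c(OCc4ccccc4)c5)O3)c2c(OCc4ccccc4)cc(OCc4ccccc4)cc2O[C@@H]1c1ccc(OCc4ccccc4)cc1)c6cc(OCc4ccccc4)c(OCc4ccccc4)c(OCc4ccccc4)c6 | intermediate
15 | 5,7,4'-tri-O-benzyl-3-O-[3,4,5-tris(benzyloxy)benzoyl]epiafzelechin-(4β→6)-8-bromo-5,7,3',4'-tetra-O-benzylepicatechin | O=C(O[C@@H]1[C@@H](c2c(OCc4ccccc4)c(Br)c3c(c2OCc4ccccc4)C[C@@H](O)[C@@H](c5ccc(OCc4ccccc4)c(OCc4ccccc4)c5)O3)c2c(OCc4ccccc4)cc(OCc4ccccc4)cc2O[C@@H]1c1ccc(OCc4ccccc4)cc1)c6cc(OCc4ccccc4)c(OCc4ccccc4)c(OCc4ccccc4)c6 | intermediate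
16 | 5,7,4'-tri-O-benzyl-3-O-[3,4,5-tris(benzyloxy)benzoyl]epiafzelechin-(4β→6)-8-bromo-5,7,3',4'-tetra-O-benzyl-3-O-[3,4,5-tris(benzyloxy)benzoyl]epicatechin | O=C(O[C@@H]1[C@@H](c2c(OCc4ccccc4)c(Br)c3c(c2OCc4ccccc4)C[C@@H](OC(=O)c7cc(OCc4ccccc4)c(OCc4ccccc4)c(OCc4ccccc4)c7)[C@@H](c5ccc(OCc4ccccc4)c(OCc4ccccc4)c5)O3)c2c(OCc4ccccc4)cc(OCc4ccccc4)cc2O[C@@H]1c1ccc(OCc4ccccc4)cc1)c6cc(OCc4ccccc4)c(OCc4ccccc4)c(OCc4ccccc4)c6 | intermediate
17 | epiafzelechin 3-O-gallate-(4β→6)-epicatechin 3-O-gallate, CNP0169607.1 (upper 2R,3R,4S; lower 2R,3R) | O=C(O[C@@H]1[C@@H](c2c(O)cc3c(c2O)C[C@@H](OC(=O)c2cc(O)c(O)c(O)c2)[C@@H](c2ccc(O)c(O)c2)O3)c2c(O)cc(O)cc2O[C@@H]1c1ccc(O)cc1)c1cc(O)c(O)c(O)c1 | target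

Total step count: 11. Longest linear sequence: 9 steps (steps 1, 2, 3, 4, 6, 8, 9, 10, 11).

Steps most likely to fail

Step 8. The addition may take the opposite regiochemistry (enol-type polarisation). The Z-geometry may be lost if the C2 benzylic cation lives long enough to rotate or to be intercepted by the gallate carbonyl. An exo approach or poor face discrimination by the catalyst would give the wrong stereochemistry, and the methide may self-condense before it is trapped. The fallback uses the established Lewis-acid condensation of flavans and sets out from 3. Purchased (−)-epiafzelechin, (2R,3R)-2-(4-hydroxyphenyl)chromane-3,5,7-triol, is benzylated (BnBr, K2CO3, DMF) to 5,7,4'-tri-O-benzyl-(−)-epiafzelechin F1. DDQ in CH2Cl2 with 2-ethoxyethanol oxidises C4 to 4β-(2-ethoxyethoxy)-5,7,4'-tri-O-benzylepiafzelechin F2. TMSOTf in CH2Cl2 at −78 °C ionises F2, and an excess of 3 captures the C4 cation through its only free ring-A position C6, trans to the C3 hydroxyl as is intrinsic to the 2,3-cis series. This should give 5,7,4'-tri-O-benzylepiafzelechin-(4β→6)-8-bromo-5,7,3',4'-tetra-O-benzylepicatechin F3. Esterification of both C3 hydroxyls with 10 (DCC, DMAP, CH2Cl2) comes back to the route at 16.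

Step 6. Attack on the crowded, electron-rich aldehyde may be slow enough for bromine–lithium scrambling with the C8 bromide or butylation of the aryllithium to compete, and the electron-rich carbinol may ionise during work-up. The fallback avoids organometallics and sets out from 6 and 5. Phenylboronic acid with catalytic propionic acid in toluene, with azeotropic removal of water, templates an ortho-specific hydroxyalkylation of the phenol by the aldehyde. This should give 5,7-bis(benzyloxy)-4-(8-bromo-5,7,3',4'-tetra-O-benzyl-3-O-TBS-epicatechin-6-yl)-2-phenyl-4H-1,3,2-benzodioxaborin F4. Transesterification with 2,2-dimethylpropane-1,3-diol in THF releases the diol and comes back to the route at 9.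

Step 4. Substitution at the crowded C6 of the brominated ring may be so slow that the temperature needed converts the silyl ether into a formate or removes the bromine. The fallback replaces electrophilic formylation by halogen–metal exchange and sets out from 4. NIS with catalytic CF3CO2H in CH2Cl2 should iodinate C6 to give 8-bromo-6-iodo-5,7,3',4'-tetra-O-benzyl-3-O-TBS-(−)-epicatechin F5. i-PrMgCl·LiCl in THF at −40 °C exchanges the iodide selectively over the bromide to give [8-bromo-5,7,3',4'-tetra-O-benzyl-3-O-TBS-epicatechin-6-yl]magnesium chloride F6. Quenching with DMF and aqueous work-up comes back to the route at 5.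

Further compounds
F1 | step 8 | 5,7,4'-tri-O-benzyl-(−)-epiafzelechin | O[C@@H]1Cc2c(OCc3ccccc3)cc(OCc3ccccc3)cc2O[C@@H]1c1ccc(OCc2ccccc2)cc1
F2 | step 8 | 4β-(2-ethoxyethoxy)-5,7,4'-tri-O-benzylepiafzelechin | O[C@@H]1[C@@H](OCCOCC)c2c(OCc3ccccc3)cc(OCc3ccccc3)cc2O[C@@H]1c1ccc(OCc2ccccc2)cc1
F3 | step 8 | 5,7,4'-tri-O-benzylepiafzelechin-(4β→6)-8-bromo-5,7,3',4'-tetra-O-benzylepicatechin | O[C@@H]1[C@@H](c2c(OCc4ccccc4)c(Br)c3c(c2OCc4ccccc4)C[C@@H](O)[C@@H](c5ccc(OCc4ccccc4)c(OCc4ccccc4)c5)O3)c2c(OCc4ccccc4)cc(OCc4ccccc4)cc2O[C@@H]1c1ccc(OCc4ccccc4)cc1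
F4 | step 6 | 5,7-bis(benzyloxy)-4-(8-bromo-5,7,3',4'-tetra-O-benzyl-3-O-TBS-epicatechin-6-yl)-2-phenyl-4H-1,3,2-benzodioxaborin | B1(c2ccccc2)Oc2cc(OCc3ccccc3)cc(OCc3ccccc3)c2C(O1)c1c(OCc4ccccc4)c(Br)c3c(c1OCc4ccccc4)C[C@@H](O[Si](C)(C)C(C)(C)C)[C@@H](c5ccc(OCc4ccccc4)c(OCc4ccccc4)c5)O3
F5 | step 4 | 8-bromo-6-iodo-5,7,3',4'-tetra-O-benzyl-3-O-TBS-(−)-epicatechin | CC(C)(C)[Si](C)(C)O[C@@H]1Cc2c(OCc3ccccc3)c(I)c(OCc3ccccc3)c(Br)c2O[C@@H]1c1ccc(OCc2ccccc2)c(OCc2ccccc2)c1
F6 | step 4 | [8-bromo-5,7,3',4'-tetra-O-benzyl-3-O-TBS-epicatechin-6-yl]magnesium chloride | CC(C)(C)[Si](C)(C)O[C@@H]1Cc2c(OCc3ccccc3)c([Mg]Cl)c(OCc3ccccc3)c(Br)c2O[C@@H]1c1ccc(OCc2ccccc2)c(OCc2ccccc2)c1
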